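**Strategy.** The 14-membered carbocycle is closed last, at C13–C14 (cembrane numbering: C1/C2 carry the cis-fused α-methylene-γ-lactone, C8 is the tertiary carbinol, C11–C12 the oxirane, C13 the acetoxy carbon, C14 the ring CH2). The step exploits that C13 is a carbinol flanked by the quaternary, non-epimerisable oxirane carbon C12 and by an unbranched methylene: a cobalt-catalysed Nozaki–Hiyama–Kishi-type addition of the primary C14 iodide to the C13 α,β-epoxy aldehyde closes the ring and sets C13 by Felkin–Anh control in one operation. The open-chain precursor already holds the lactone, both E-olefins, C8–OH and the oxirane; it is assembled from (S)-linalool and an allylation-derived lactone by cross-metathesis.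

Key step: step 16

Assumption: (S)-(+)-linalool of high enantiomeric purity and the chiral carbazole bis(oxazoline) ligand of step 5 are taken as purchasable; C1–C20 below are the cembrane positions defined above.

**Step 1**
Reactants: 1 2-(tert-butyldimethylsilyloxy)acetaldehyde; 2 methyl acrylate
Product: 3 methyl 4-(tert-butyldimethylsilyloxy)-3-hydroxy-2-methylenebutanoate (racemic)
Conditions: DABCO (0.5 equiv), MeOH, rt
Reagents that add atoms: none
Why: Morita–Baylis–Hillman reaction of the reactive α-silyloxy aldehyde with the acrylate; the new carbinol centre is racemic and is erased in step 2.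

**Step 2**
Reactants: 3 methyl 4-(tert-butyldimethylsilyloxy)-3-hydroxy-2-methylenebutanoate
Product: 4 methyl (Z)-2-(bromomethyl)-4-(tert-butyldimethylsilyloxy)but-2-enoate
Conditions: NBS, Me2S, CH2Cl2, 0 °C to rt
Reagents that add atoms: N-bromosuccinimide, O=C1CCC(=O)N1Br
Why: Corey–Kim-type activation of the allylic alcohol as an alkoxysulfonium ion and SN2' attack of bromide should give the thermodynamically preferred (Z)-bromide (CH2OTBS trans to the ester); no stereocentre remains.

**Step 3**
Reactants: 5 pent-1-en-4-yne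
Product: 7 (E)-3-methylhexa-2,5-dien-1-ol, via alkenylalane 6 (not isolated)
Conditions: AlMe3, Cp2ZrCl2 (25 mol %), CH2Cl2, 0 °C to rt; then n-BuLi, (CH2O)n, THF, 0 °C to rt
Reagents that add atoms: trimethylaluminium, C[Al](C)C; formaldehyde (from paraformaldehyde), C=O
Why: Negishi zirconium-catalysed carboalumination adds methyl and aluminium syn to the alkyne only (aluminium terminal), and trapping of the ate complex with formaldehyde proceeds with retention, fixing the (E)-trisubstituted olefin.

**Step 4**
Reactants: 7 (E)-3-methylhexa-2,5-dien-1-ol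
Product: 8 (E)-3-methylhexa-2,5-dienal
Conditions: MnO2, CH2Cl2, rt
Reagents that add atoms: none
Why: MnO2 oxidation is selective for the allylic alcohol and neutral, so the skipped diene should not move into conjugation and the (E)-geometry is kept.

**Step 5**
Reactants: 8 (E)-3-methylhexa-2,5-dienal; 4 methyl (Z)-2-(bromomethyl)-4-(tert-butyldimethylsilyloxy)but-2-enoate
Product: 11 (4R,5S)-4-[(tert-butyldimethylsilyloxy)methyl]-3-methylene-5-[(E)-2-methylpenta-1,4-dien-1-yl]dihydrofuran-2(3H)-one (cis), via allylchromium species 9 (not isolated), via syn-hydroxy ester 10 (not isolated)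
Conditions: CrCl2 (10 mol %), chiral carbazole bis(oxazoline) ligand (12 mol %, enantiomer for Re-face attack), Mn, iPr2NEt, Me3SiCl, THF, 0 °C; then PPTS, MeOH–CH2Cl2, rt
Reagents that add atoms: none
Why: Catalytic asymmetric Nozaki–Hiyama–Kishi 2-(alkoxycarbonyl)allylation: allylchromium 9 adds at its γ-carbon through a chair transition state to give the syn adduct, the chiral chromium complex selects the Re face of the enal (sets C2 as S and with it C1), and lactonisation of syn-hydroxy ester 10 gives the cis-lactone.

**Step 6**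
Reactants: 11 silyloxymethyl lactone
Product: 12 (4R,5S)-4-(hydroxymethyl)-3-methylene-5-[(E)-2-methylpenta-1,4-dien-1-yl]dihydrofuran-2(3H)-one
Conditions: HF·pyridine, pyridine, THF, 0 °C to rt
Reagents that add atoms: none
Why: Fluoride-mediated desilylation under buffered, weakly acidic conditions should free the primary alcohol without conjugate addition to the α-methylene lactone or translactonisation; no stereocentre is touched.

**Step 7**
Reactants: 12 hydroxymethyl lactone
Product: 13 (4S,5S)-4-(iodomethyl)-3-methylene-5-[(E)-2-methylpenta-1,4-dien-1-yl]dihydrofuran-2(3H)-one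
Conditions: I2, PPh3, imidazole, CH2Cl2, 0 °C
Reagents that add atoms: iodine, II
Why: Appel-type iodination (alkoxyphosphonium, SN2 at the primary carbon) under neutral conditions leaves the acrylate and both lactone stereocentres untouched.

**Step 8**
Reactants: 14 (S)-(+)-linalool
Product: 15 (S)-triethyl[(3,7-dimethylocta-1,6-dien-3-yl)oxy]silane
Conditions: Et3SiOTf, 2,6-lutidine, CH2Cl2, −78 to 0 °C
Reagents that add atoms: triethylsilyl trifluoromethanesulfonate, CC[Si](CC)(CC)OS(=O)(=O)C(F)(F)F
Why: Silylation of the hindered tertiary alcohol with the silyl triflate masks it as a non-nucleophilic ether for steps 9 to 12; C8 is not involved.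

**Step 9**
Reactants: 15 linalool triethylsilyl ether
Product: 17 (S)-4-methyl-4-(triethylsilyloxy)hex-5-enal, via ozonide 16 (not isolated)
Conditions: O3 (1 equiv, Sudan red end point), CH2Cl2, pyridine (cat.), −78 °C; then Me2S, −78 °C to rt
Reagents that add atoms: ozone, [O-][O+]=O
Why: Ozonolysis with one equivalent of ozone should cleave the electron-rich trisubstituted olefin much faster than the hindered vinyl group, and Me2S reduces ozonide 16 to the aldehyde; C8 is untouched.

**Step 10**
Reactants: 17 (S)-4-methyl-4-(triethylsilyloxy)hex-5-enal; 18 ethyl 2-[bis(2,2,2-trifluoroethoxy)phosphoryl]propanoate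
Product: 19 ethyl (2Z,6S)-2,6-dimethyl-6-(triethylsilyloxy)octa-2,7-dienoate
Conditions: KN(SiMe3)2, 18-crown-6, THF, −78 °C
Reagents that add atoms: none
Why: Still–Gennari olefination: the electron-poor phosphonate under dissociating conditions eliminates kinetically to the (Z)-2-methyl enoate, the geometry that later places C10 and C13 cis on the oxirane.

**Step 11**
Reactants: 19 (Z)-enoate
Product: 20 (2Z,6S)-2,6-dimethyl-6-(triethylsilyloxy)octa-2,7-dien-1-ol
Conditions: iBu2AlH, CH2Cl2, −78 °C
Reagents that add atoms: none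
Why: 1,2-Reduction of the ester by the aluminium hydride at low temperature should give the allylic alcohol without isomerising the (Z)-olefin or touching the silyl ether.

**Step 12**
Reactants: 20 (Z)-allylic alcohol
Product: 21 [(2R,3S)-2-methyl-3-[(3S)-3-methyl-3-(triethylsilyloxy)pent-4-en-1-yl]oxiran-2-yl]methanol
Conditions: Ti(OiPr)4 (20 mol %), D-(−)-diisopropyl tartrate (24 mol %), t-BuOOH, 4 Å molecular sieves, CH2Cl2, −20 °C
Reagents that add atoms: tert-butyl hydroperoxide, CC(C)(C)OO
Why: Sharpless asymmetric epoxidation: the titanium tartrate complex delivers oxygen to one face of the allylic olefin under reagent control (2R,3S), syn-addition keeps C10 and C13 cis, and the isolated vinyl group is not epoxidised.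

**Step 13**
Reactants: 21 silyl-protected epoxy alcohol
Product: 22 [(2R,3S)-3-[(3S)-3-hydroxy-3-methylpent-4-en-1-yl]-2-methyloxiran-2-yl]methanol
Conditions: Bu4NF, AcOH, THF, 0 °C to rt
Reagents that add atoms: none
Why: Acetic-acid-buffered fluoride desilylation avoids a free alkoxide that could open the oxirane and frees the tertiary allylic alcohol, whose unprotected form is the better cross-metathesis partner; no stereocentre is affected.

**Step 14**
Reactants: 22 epoxy diol; 13 iodomethyl lactone
Product: 23 (4S,5S)-5-[(1E,4E,6S)-6-hydroxy-8-[(2S,3R)-3-(hydroxymethyl)-3-methyloxiran-2-yl]-2,6-dimethylocta-1,4-dien-1-yl]-4-(iodomethyl)-3-methylenedihydrofuran-2(3H)-one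
Conditions: second-generation Grubbs catalyst RuCl2(=CHPh)(PCy3)(H2IMes) (10 mol %), 1,4-benzoquinone (10 mol %), 22 (2 equiv), CH2Cl2, 40 °C
Reagents that add atoms: none
Why: Olefin cross-metathesis between the unhindered allyl terminus of 13 and the vinyl carbinol of 22 should give the (E)-olefin because of the quaternary allylic carbon; the trisubstituted olefin and the exo-methylene acrylate are unreactive and benzoquinone suppresses double-bond migration.

**Step 15**
Reactants: 23 seco diol iodide
Product: 24 (2S,3S)-3-[(3S,4E,7E)-3-hydroxy-8-[(2S,3S)-3-(iodomethyl)-4-methylene-5-oxotetrahydrofuran-2-yl]-3,7-dimethylocta-4,7-dien-1-yl]-2-methyloxirane-2-carbaldehyde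
Conditions: Dess–Martin periodinane, NaHCO3, CH2Cl2, 0 °C to rt
Reagents that add atoms: none
Why: Buffered Dess–Martin oxidation converts only the primary alcohol (the tertiary one cannot be oxidised) into the α,β-epoxy aldehyde, whose quaternary α-carbon cannot epimerise.

**Step 16**
Reactants: 24 seco iodo epoxy aldehyde
Product: 26 (1S,2S,3E,6E,8S,11S,12R,13R)-11,12-epoxy-8,13-dihydroxycembra-3,6,15(17)-trien-16,2-olide, via alkylchromium species 25 (not isolated)
Conditions: CrCl2 (10 equiv), cobalt phthalocyanine C32H16CoN8 (10 mol %), DMF, 25 °C, 24 added over 12 h (final 0.002 M)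
Reagents that add atoms: none
Why: Cobalt phthalocyanine, reduced by CrCl2 to nucleophilic monovalent cobalt, takes up the C14–I carbon and releases the primary C14 radical, which a second divalent chromium captures as alkylchromium 25; this weakly basic, oxophilic reagent adds to the chromium-activated C13 aldehyde. The closest known reaction type is the Nozaki–Hiyama–Kishi macrocyclisation, here in its cobalt-catalysed alkyl-iodide version. The 14-membered carbocycle is the only ring closed, by 14-exo-trig attack of C14 on the C13 carbonyl under high dilution. The new stereocentre C13 is controlled by the adjacent quaternary oxirane carbon C12: Felkin–Anh/Cornforth attack anti to the C12–O bond and past the C12 methyl, not the C11 ring carbon, should give the anti (13R) epoxy alcohol. The step needs chemoselectivity for the aldehyde over lactone, acrylate and oxirane, which the low nucleophilicity of alkylchromium secures, and C12 bears no hydrogen, so the aldehyde cannot epimerise. The two (E)-olefins, the cis-oxirane and the cis-lactone limit the conformations of the chain and should favour ring closure over oligomerisation.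

**Step 17**
Reactants: 26 macrocyclic epoxy diol
Product: 27 (1S,2S,3E,6E,8S,11S,12S,13R)-13-acetoxy-11,12-epoxy-8-hydroxycembra-3,6,15(17)-trien-16,2-olide (target)
Conditions: Ac2O, pyridine, DMAP (cat.), CH2Cl2, 0 °C
Reagents that add atoms: acetic anhydride, CC(=O)OC(C)=O
Why: DMAP-catalysed acylation of the secondary C13 hydroxyl with retention; the tertiary C8 hydroxyl is too hindered to react at 0 °C, and prompt acetylation forestalls transfer of the lactone acyl group to O13.

**Compound list**

1 | 2-(tert-butyldimethylsilyloxy)acetaldehyde | O=CCO[Si](C)(C)C(C)(C)C | starting material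
2 | methyl acrylate | C=CC(=O)OC | starting material
3 | methyl 4-(tert-butyldimethylsilyloxy)-3-hydroxy-2-methylenebutanoate (racemic) | C=C(C(=O)OC)C(O)CO[Si](C)(C)C(C)(C)C | intermediate
4 | methyl (Z)-2-(bromomethyl)-4-(tert-butyldimethylsilyloxy)but-2-enoate | BrC/C(C(=O)OC)=C\CO[Si](C)(C)C(C)(C)C | intermediate
5 | pent-1-en-4-yne | C#CCC=C | starting material
6 | (E)-dimethyl(2-methylpenta-1,4-dien-1-yl)alane | C=CC/C(C)=C/[Al](C)C | intermediate (not isolated)
7 | (E)-3-methylhexa-2,5-dien-1-ol | C=CC/C(C)=C/CO | intermediate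
8 | (E)-3-methylhexa-2,5-dienal | C=CC/C(C)=C/C=O | intermediate
9 | methyl (Z)-4-(tert-butyldimethylsilyloxy)-2-[(dichlorochromio)methyl]but-2-enoate (allylchromium species, chiral ligand omitted) | Cl[Cr](Cl)C/C(C(=O)OC)=C\CO[Si](C)(C)C(C)(C)C | intermediate (not isolated)
10 | methyl (3R,4S,5E)-3-[(tert-butyldimethylsilyloxy)methyl]-4-hydroxy-6-methyl-2-methylenenona-5,8-dienoate | C=C(C(=O)OC)[C@H](CO[Si](C)(C)C(C)(C)C)[C@@H](O)/C=C(\C)CC=C | intermediate (not isolated)
11 | (4R,5S)-4-[(tert-butyldimethylsilyloxy)methyl]-3-methylene-5-[(E)-2-methylpenta-1,4-dien-1-yl]dihydrofuran-2(3H)-one | C=C1C(=O)O[C@@H](/C=C(\C)CC=C)[C@H]1CO[Si](C)(C)C(C)(C)C | intermediate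
12 | (4R,5S)-4-(hydroxymethyl)-3-methylene-5-[(E)-2-methylpenta-1,4-dien-1-yl]dihydrofuran-2(3H)-one | C=C1C(=O)O[C@@H](/C=C(\C)CC=C)[C@H]1CO | intermediate
13 | (4S,5S)-4-(iodomethyl)-3-methylene-5-[(E)-2-methylpenta-1,4-dien-1-yl]dihydrofuran-2(3H)-one | C=C1C(=O)O[C@@H](/C=C(\C)CC=C)[C@H]1CI | intermediate
14 | (S)-(+)-linalool | C=C[C@@](C)(O)CCC=C(C)C | starting material
15 | (S)-triethyl[(3,7-dimethylocta-1,6-dien-3-yl)oxy]silane | C=C[C@@](C)(O[Si](CC)(CC)CC)CCC=C(C)C | intermediate
16 | ozonide of 15 at the trisubstituted olefin (3,3-dimethyl-1,2,4-trioxolane; new acetal carbon unassigned) | CC1(C)OOC(CC[C@@](C)(C=C)O[Si](CC)(CC)CC)O1 | intermediate (not isolated)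
17 | (S)-4-methyl-4-(triethylsilyloxy)hex-5-enal | C=C[C@@](C)(O[Si](CC)(CC)CC)CCC=O | intermediate
18 | ethyl 2-[bis(2,2,2-trifluoroethoxy)phosphoryl]propanoate | CCOC(=O)C(C)P(=O)(OCC(F)(F)F)OCC(F)(F)F | starting material
19 | ethyl (2Z,6S)-2,6-dimethyl-6-(triethylsilyloxy)octa-2,7-dienoate | C=C[C@@](C)(O[Si](CC)(CC)CC)CC/C=C(/C)C(=O)OCC | intermediate
20 | (2Z,6S)-2,6-dimethyl-6-(triethylsilyloxy)octa-2,7-dien-1-ol | C=C[C@@](C)(O[Si](CC)(CC)CC)CC/C=C(/C)CO | intermediate
21 | [(2R,3S)-2-methyl-3-[(3S)-3-methyl-3-(triethylsilyloxy)pent-4-en-1-yl]oxiran-2-yl]methanol | C=C[C@@](C)(O[Si](CC)(CC)CC)CC[C@@H]1O[C@]1(C)CO | intermediate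
22 | [(2R,3S)-3-[(3S)-3-hydroxy-3-methylpent-4-en-1-yl]-2-methyloxiran-2-yl]methanol | C=C[C@@](C)(O)CC[C@@H]1O[C@]1(C)CO | intermediate
23 | seco diol iodide (C13 CH2OH, C14 CH2I; name in step 14) | C=C1C(=O)O[C@@H](/C=C(\C)C/C=C/[C@@](C)(O)CC[C@@H]2O[C@]2(C)CO)[C@H]1CI | intermediate
24 | seco iodo epoxy aldehyde (C13 CHO, C14 CH2I; name in step 15) | C=C1C(=O)O[C@@H](/C=C(\C)C/C=C/[C@@](C)(O)CC[C@@H]2O[C@]2(C)C=O)[C@H]1CI | intermediate
25 | alkylchromium dichloride of 24 (C14–CrCl2) | C=C1C(=O)O[C@@H](/C=C(\C)C/C=C/[C@@](C)(O)CC[C@@H]2O[C@]2(C)C=O)[C@H]1C[Cr](Cl)Cl | intermediate (not isolated)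
26 | (1S,2S,3E,6E,8S,11S,12R,13R)-11,12-epoxy-8,13-dihydroxycembra-3,6,15(17)-trien-16,2-olide | C=C1C(=O)O[C@H]2/C=C(\C)C/C=C/[C@@](C)(O)CC[C@@H]3O[C@]3(C)[C@H](O)C[C@@H]12 | intermediate
27 | (1S,2S,3E,6E,8S,11S,12S,13R)-13-acetoxy-11,12-epoxy-8-hydroxycembra-3,6,15(17)-trien-16,2-olide | C=C1C(=O)O[C@H]2/C=C(\C)C/C=C/[C@@](C)(O)CC[C@@H]3O[C@]3(C)[C@H](OC(C)=O)C[C@@H]12 | target

**Step count and risks**

Total: 17 steps. Longest linear sequence: 10 steps (steps 8 to 17, from (S)-linalool).

Step 16. Divalent chromium may reductively open the α,β-epoxy aldehyde before the alkylchromium forms. Slow carbon–chromium bond formation at high dilution may let protonation at C14 or oligomerisation win. Trivalent chromium may promote opening of the oxirane by the C8 hydroxyl, or the aldehyde may be attacked on the wrong face. The fallback sets out from 24 and comes back at 26. Pinnick oxidation (NaClO2, NaH2PO4, 2-methyl-2-butene) should give the glycidic acid F1, and EtSH with EDC and DMAP its S-ethyl thioester F2. Zinc dust (LiCl, THF) should insert into the C14–I bond to give the alkylzinc iodide F3. Under PdCl2(PPh3)2 at high dilution F3 should close the ring by intramolecular Fukuyama coupling to the macrocyclic α,β-epoxy ketone F4. Zn(BH4)2 in Et2O at −20 °C, delivering hydride to the zinc chelate of carbonyl and oxirane oxygens, should then give the anti epoxy alcohol 26.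

Step 14. The valuable iodide 13 may homodimerise, ruthenium hydrides may move its terminal double bond into conjugation, or turnover at the hindered vinyl carbinol may be low. The fallback sets out from 22 and 7 and comes back at 24. 22 is cross-metathesised with an excess of the cheap dienol 7 (same catalyst) to the triol F5, and MnO2 oxidises only its allylic alcohol to the enal F6. The chromium-catalysed asymmetric allylation of step 5 with bromide 4 is then run on F6 (through allylchromium 9 and the syn-hydroxy ester F7) to give the silyloxymethyl lactone F8. Dess–Martin oxidation of the one remaining primary alcohol should give the epoxy aldehyde F9, HF·pyridine the alcohol F10, and I2/PPh3/imidazole the iodo aldehyde 24.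

Step 5. Face selection by the chiral chromium complex on the γ-substituted allyl reagent may be poor, so that enantiomeric purity is eroded. The fallback sets out from 8 and 4 and comes back at 12; it replaces catalyst control by resolution. Stoichiometric CrCl2 without ligand should give the racemic syn adduct (10 together with its enantiomer F11), and lactonisation the racemic cis-lactone (11 together with its enantiomer F12). HF·pyridine then gives the racemic alcohol (12 together with its enantiomer F13). Lipase-catalysed acetylation (Burkholderia cepacia lipase, vinyl acetate, tert-butyl methyl ether) is expected to esterify one antipode. If F13 is converted into its acetate F14, unreacted 12 is separated by chromatography. If the enzyme prefers 12, its acetate F15 is collected and cleaved by the same lipase in ethanol.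

**Further compounds**

F1 | step 16 | glycidic acid (C13 carboxylic acid analogue of 24) | C=C1C(=O)O[C@@H](/C=C(\C)C/C=C/[C@@](C)(O)CC[C@@H]2O[C@]2(C)C(=O)O)[C@H]1CI
F2 | step 16 | S-ethyl thioester of F1 | C=C1C(=O)O[C@@H](/C=C(\C)C/C=C/[C@@](C)(O)CC[C@@H]2O[C@]2(C)C(=O)SCC)[C@H]1CI
F3 | step 16 | alkylzinc iodide of F2 (C14–ZnI) | C=C1C(=O)O[C@@H](/C=C(\C)C/C=C/[C@@](C)(O)CC[C@@H]2O[C@]2(C)C(=O)SCC)[C@H]1C[Zn]I
F4 | step 16 | macrocyclic α,β-epoxy ketone (13-oxo analogue of 26) | C=C1C(=O)O[C@H]2/C=C(\C)C/C=C/[C@@](C)(O)CC[C@@H]3O[C@]3(C)C(=O)C[C@@H]12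
F5 | step 14 | (2E,5E,7S)-9-[(2S,3R)-3-(hydroxymethyl)-3-methyloxiran-2-yl]-3,7-dimethylnona-2,5-diene-1,7-diol | OC/C=C(\C)C/C=C/[C@@](C)(O)CC[C@@H]1O[C@]1(C)CO
F6 | step 14 | enal from F5 (C2 aldehyde) | O=C/C=C(\C)C/C=C/[C@@](C)(O)CC[C@@H]1O[C@]1(C)CO
F7 | step 14 | syn-hydroxy ester from F6 and 4 | C=C(C(=O)OC)[C@H](CO[Si](C)(C)C(C)(C)C)[C@@H](O)/C=C(\C)C/C=C/[C@@](C)(O)CC[C@@H]1O[C@]1(C)CO
F8 | step 14 | silyloxymethyl lactone diol (C14 OTBS analogue of 23) | C=C1C(=O)O[C@@H](/C=C(\C)C/C=C/[C@@](C)(O)CC[C@@H]2O[C@]2(C)CO)[C@H]1CO[Si](C)(C)C(C)(C)C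
F9 | step 14 | silyloxymethyl lactone epoxy aldehyde (C14 OTBS analogue of 24) | C=C1C(=O)O[C@@H](/C=C(\C)C/C=C/[C@@](C)(O)CC[C@@H]2O[C@]2(C)C=O)[C@H]1CO[Si](C)(C)C(C)(C)C
F10 | step 14 | hydroxymethyl lactone epoxy aldehyde (C14 OH analogue of 24) | C=C1C(=O)O[C@@H](/C=C(\C)C/C=C/[C@@](C)(O)CC[C@@H]2O[C@]2(C)C=O)[C@H]1CO
F11 | step 5 | enantiomer of 10 | C=C(C(=O)OC)[C@@H](CO[Si](C)(C)C(C)(C)C)[C@H](O)/C=C(\C)CC=C
F12 | step 5 | enantiomer of 11 | C=C1C(=O)O[C@H](/C=C(\C)CC=C)[C@@H]1CO[Si](C)(C)C(C)(C)C
F13 | step 5 | enantiomer of 12 | C=C1C(=O)O[C@H](/C=C(\C)CC=C)[C@@H]1CO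
F14 | step 5 | acetate of F13 | C=C1C(=O)O[C@H](/C=C(\C)CC=C)[C@@H]1COC(C)=O
F15 | step 5 | acetate of 12 | C=C1C(=O)O[C@@H](/C=C(\C)CC=C)[C@H]1COC(C)=O
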